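**Plan**

- Retrosynthesis: free the phenols from benzyl ethers and remove the two enol methyl ethers; open each 4-hydroxy-2-pyranone at its O1–C2 lactone bond to a 3,5-dioxo ester; cut both C5–C6 bonds to reach an α-truxilloyl bis-imidazolide and two acetoacetate dianions; split the cyclobutane into two molecules of p-coumaric acid.
- Enabling feature: in each pyranone, C6 is the acyl carbon carried by cyclobutane carbon C1 or C3, and C5, C4, C3 and C2 are the four carbons of an acetoacetate. Both C5–C6 bonds can therefore be made in one operation on the symmetric diacid.
- Forward order: the cyclobutane is made first by photodimerisation, then benzylation and CDI activation, then the two-directional chain extension; both pyranone rings close together by lactonisation, followed by O-methylation and debenzylation.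
- Stereochemistry: all four ring stereocentres come from the crystal-controlled head-to-tail dimerisation (α-truxillic pattern: pyranonyl groups 1,3-trans, aryl groups 2,4-trans). The target is centrosymmetric and achiral, so only relative configuration matters, and no later step enolises the ring methines.

Key step: step 4

Assumption: commercial trans-p-coumaric acid is taken to crystallise in the photoactive head-to-tail packing, so that irradiation of the solid gives the α-truxillic dimer.

**Route**

Step 1
Reactants: 1 trans-p-coumaric acid (two molecules)
Product: 2 4,4′-dihydroxy-α-truxillic acid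
Conditions: hν (medium-pressure Hg lamp, borosilicate filter), finely ground crystals of 1 stirred as a suspension in hexane, 23 °C
Reagents that add atoms: none
Why: Topochemical [2+2] photocycloaddition in the crystal, where centrosymmetric head-to-tail pairs of molecules hold their C=C bonds parallel and within bonding distance, so the lattice alone should set all four stereocentres with retention of the trans alkene geometry (acids 1,3-trans, aryls 2,4-trans, each acid cis to one aryl neighbour and trans to the other).

Step 2
Reactants: 2 4,4′-dihydroxy-α-truxillic acid; 3 benzyl bromide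
Product: 4 4,4′-bis(benzyloxy)-α-truxillic acid
Conditions: BnBr (3 equiv), NaOH (6 equiv), EtOH–H2O, reflux; then aqueous HCl to pH 2
Reagents that add atoms: benzyl bromide, BrCc1ccccc1
Why: Williamson ether synthesis on the tetra-anion, in which the phenoxides are far better nucleophiles than the carboxylates and any benzyl ester formed in passing is saponified by the excess hydroxide, while the carboxylate α-CH bonds are not acidic under these conditions and the ring configuration should be retained.

Step 3
Reactants: 4 4,4′-bis(benzyloxy)-α-truxillic acid; 5 1,1′-carbonyldiimidazole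
Product: 6 4,4′-bis(benzyloxy)-α-truxilloyl bis-imidazolide
Conditions: CDI (2.3 equiv), THF, 23 → 40 °C; concentrate, quick cold-water wash of the CH2Cl2 solution, dry
Reagents that add atoms: 1,1′-carbonyldiimidazole, O=C(n1ccnc1)n1ccnc1
Why: Carboxylic acid activation as the acyl imidazolide, driven by loss of CO2 under neutral conditions that leave the ring methines alone, and the wash removes the liberated imidazole so that no N–H acid reaches the carbanion of the next step.

Step 4
Reactants: 6 4,4′-bis(benzyloxy)-α-truxilloyl bis-imidazolide; 7 methyl acetoacetate
Product: 9 dimethyl 5,5′-[(1α,2α,3β,4β)-2,4-bis(4-benzyloxyphenyl)cyclobutane-1,3-diyl]bis(3,5-dioxopentanoate), via methyl acetoacetate dianion 8 (not isolated)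
Conditions: methyl acetoacetate 7 (7.0 equiv), NaH (7.5 equiv), THF, 0 °C; n-BuLi (7.0 equiv), 0 °C; then 6 in THF, −78 → 0 °C; 1 M HCl to pH 3
Reagents that add atoms: methyl acetoacetate, CC(=O)CC(=O)OC
Why: The terminal carbanion of dianion 8 adds to each imidazolide carbonyl of 6 and the tetrahedral adduct expels imidazolide, so both pyranone C5–C6 bonds form in one operation; each new 3,5-dioxo ester is deprotonated at once by surplus dianion (hence about three equivalents of 8 per acyl group) and stays an unreactive polyanion until the acid quench. The closest known reaction type is the γ-selective Claisen acylation of β-keto ester dianions by acyl imidazoles, esters or N-methoxy-N-methylamides. No ring is closed and no stereocentre is created. The step needs acylation at the γ-carbon in preference to the α-carbon or oxygen, which the much higher basicity and nucleophilicity of the terminal carbanion should secure. It also needs addition to outrun deprotonation of the ring methines, which is favoured by the high electrophilicity of the azolide at −78 °C and by each methine being tertiary, flanked by two aryl-bearing carbons, and able to enolise only to a double bond exocyclic to the four-membered ring. The two acyl groups lie 1,3-trans on opposite faces of the cyclobutane and should therefore react independently.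

Step 5
Reactants: 9 dimethyl 5,5′-[(1α,2α,3β,4β)-2,4-bis(4-benzyloxyphenyl)cyclobutane-1,3-diyl]bis(3,5-dioxopentanoate)
Product: 10 6,6′-[(1α,2α,3β,4β)-2,4-bis(4-benzyloxyphenyl)cyclobutane-1,3-diyl]bis(4-hydroxy-2H-pyran-2-one)
Conditions: DBU (4 equiv), toluene, 80 °C; then 1 M HCl
Reagents that add atoms: none
Why: Base-mediated enol lactonisation, the standard closure of 3,5-dioxo esters to 4-hydroxy-2-pyranones, in which the C5 enolate oxygen attacks the ester carbonyl (6-exo-trig) with loss of methoxide and the acidic pyranone is trapped as its DBU salt, while the chain enolises between its two ketones and not towards the ring, so the methines should stay untouched.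

Step 6
Reactants: 10 6,6′-[(1α,2α,3β,4β)-2,4-bis(4-benzyloxyphenyl)cyclobutane-1,3-diyl]bis(4-hydroxy-2H-pyran-2-one); 11 dimethyl sulfate
Product: 12 6,6′-[(1α,2α,3β,4β)-2,4-bis(4-benzyloxyphenyl)cyclobutane-1,3-diyl]bis(4-methoxy-2H-pyran-2-one)
Conditions: Me2SO4 (2.4 equiv), K2CO3 (3 equiv), acetone, reflux
Reagents that add atoms: dimethyl sulfate, COS(=O)(=O)OC
Why: O-alkylation of the 4-hydroxy-2-pyranone anion with the hard electrophile Me2SO4, conditions under which such anions are known to give 4-methoxy-2-pyranones in preference to 2-methoxy-4-pyranones or C3-methylation, with the benzyl ethers and the cyclobutane inert to K2CO3.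

Step 7
Reactants: 12 6,6′-[(1α,2α,3β,4β)-2,4-bis(4-benzyloxyphenyl)cyclobutane-1,3-diyl]bis(4-methoxy-2H-pyran-2-one)
Product: 13 6,6′-[(1α,2α,3β,4β)-2,4-bis(4-hydroxyphenyl)cyclobutane-1,3-diyl]bis(4-methoxy-2H-pyran-2-one) (target, CNP0273697.2)
Conditions: BCl3 (6 equiv), pentamethylbenzene (8 equiv), CH2Cl2, −78 °C; then H2O
Reagents that add atoms: none
Why: Lewis acid-mediated cleavage of aryl benzyl ethers with BCl3 and pentamethylbenzene as a non-basic cation scavenger, in which the benzyl–oxygen bond should ionise at −78 °C while the methyl enol ethers and lactones, which would require SN2 attack of chloride at methyl, remain intact and the scavenger prevents Friedel–Crafts benzylation of the freed phenols.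

**Compound list**

1 | trans-p-coumaric acid, (E)-3-(4-hydroxyphenyl)prop-2-enoic acid | OC(=O)/C=C/c1ccc(O)cc1 | starting material
2 | 4,4′-dihydroxy-α-truxillic acid, (1α,2α,3β,4β)-2,4-bis(4-hydroxyphenyl)cyclobutane-1,3-dicarboxylic acid (centrosymmetric, meso) | OC(=O)[C@H]1[C@H](c2ccc(O)cc2)[C@H](C(=O)O)[C@H]1c1ccc(O)cc1 | intermediate
3 | benzyl bromide | BrCc1ccccc1 | starting material
4 | 4,4′-bis(benzyloxy)-α-truxillic acid, (1α,2α,3β,4β)-2,4-bis(4-benzyloxyphenyl)cyclobutane-1,3-dicarboxylic acid | OC(=O)[C@H]1[C@H](c2ccc(OCc3ccccc3)cc2)[C@H](C(=O)O)[C@H]1c1ccc(OCc2ccccc2)cc1 | intermediate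
5 | 1,1′-carbonyldiimidazole | O=C(n1ccnc1)n1ccnc1 | starting material
6 | 4,4′-bis(benzyloxy)-α-truxilloyl bis-imidazolide, (1α,2α,3β,4β) | O=C(n1ccnc1)[C@H]1[C@H](c2ccc(OCc3ccccc3)cc2)[C@H](C(=O)n2ccnc2)[C@H]1c1ccc(OCc2ccccc2)cc1 | intermediate
7 | methyl acetoacetate | CC(=O)CC(=O)OC | starting material
8 | sodium lithium dianion of methyl acetoacetate | [CH2-]C(=O)[CH-]C(=O)OC.[Na+].[Li+] | intermediate
9 | dimethyl 5,5′-[(1α,2α,3β,4β)-2,4-bis(4-benzyloxyphenyl)cyclobutane-1,3-diyl]bis(3,5-dioxopentanoate), drawn as the keto form | COC(=O)CC(=O)CC(=O)[C@H]1[C@H](c2ccc(OCc3ccccc3)cc2)[C@H](C(=O)CC(=O)CC(=O)OC)[C@H]1c1ccc(OCc2ccccc2)cc1 | intermediate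
10 | 6,6′-[(1α,2α,3β,4β)-2,4-bis(4-benzyloxyphenyl)cyclobutane-1,3-diyl]bis(4-hydroxy-2H-pyran-2-one) | Oc1cc(=O)oc([C@H]2[C@H](c3ccc(OCc4ccccc4)cc3)[C@H](c3cc(O)cc(=O)o3)[C@H]2c2ccc(OCc3ccccc3)cc2)c1 | intermediate
11 | dimethyl sulfate | COS(=O)(=O)OC | starting material
12 | 6,6′-[(1α,2α,3β,4β)-2,4-bis(4-benzyloxyphenyl)cyclobutane-1,3-diyl]bis(4-methoxy-2H-pyran-2-one) | COc1cc(=O)oc([C@H]2[C@H](c3ccc(OCc4ccccc4)cc3)[C@H](c3cc(OC)cc(=O)o3)[C@H]2c2ccc(OCc3ccccc3)cc2)c1 | intermediate
13 | 6,6′-[(1α,2α,3β,4β)-2,4-bis(4-hydroxyphenyl)cyclobutane-1,3-diyl]bis(4-methoxy-2H-pyran-2-one), CNP0273697.2 | COc1cc(=O)oc([C@H]2[C@H](c3ccc(O)cc3)[C@H](c3cc(OC)cc(=O)o3)[C@H]2c2ccc(O)cc2)c1 | target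

**Step count and risks**

Total step count: 7. Longest linear sequence: 7 steps, from 1 to 13.

Steps most likely to fail:

1. Step 4. The dianion may act as a base on the ring methine next to the azolide carbonyl instead of adding to it, which would epimerise the ring or eliminate imidazolide towards a ketene. The second acylation may also stall once the half-reacted polyanion has formed. The fallback sets out from compound 6: adding N,O-dimethylhydroxylamine hydrochloride and Et3N to its THF solution should convert both azolides into the bis(N-methoxy-N-methylamide) of 4,4′-bis(benzyloxy)-α-truxillic acid F1. Its α-CH bonds are far less acidic, and its adducts with dianion 8 (THF, −78 → 0 °C) persist as chelated tetrahedral intermediates until the acid quench. The same two C5–C6 bonds are formed, and the sequence comes back to the route at compound 9.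

2. Step 7. The Lewis acid may bind the pyranone carbonyls and remove the enol methyl groups together with the benzyl groups, or the benzyl cation may alkylate the phenol rings. The fallback sets out from compound 12 and removes the benzyl ethers by catalytic hydrogenolysis (H2 at 1 atm, Pd/C, EtOAc–THF, 23 °C), stopped as soon as the benzyl ethers are consumed so that the electron-rich pyranone double bonds are not reduced. It comes back to the route at compound 13 and makes no new compound (F0).

3. Step 6. The ambident pyranone anion may be alkylated at the wrong site (the C2 oxygen or C3) in one of the two rings, and both rings must react correctly in the same molecule. The fallback sets out from compound 10 and uses a Mitsunobu etherification with methanol (PPh3, diisopropyl azodicarboxylate, THF, 0 → 23 °C). This engages the pyranone as the acidic partner without a free anion and is established for 4-O-alkylation of 4-hydroxy-2-pyranones. It comes back to the route at compound 12 and makes no new compound (F0).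

Further compounds
F1 | step 4 | bis(N-methoxy-N-methylamide) of 4,4′-bis(benzyloxy)-α-truxillic acid, (1α,2α,3β,4β) | CON(C)C(=O)[C@H]1[C@H](c2ccc(OCc3ccccc3)cc2)[C@H](C(=O)N(C)OC)[C@H]1c1ccc(OCc2ccccc2)cc1
F0 | step 7 | none | none
F0 | step 6 | none | none
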